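**Retrosynthetic overview**

1. Feature: the ketone carbon C1 of the three-carbon chain is bonded to C1 of ring A (the 4-hydroxy-3,5-dimethoxyphenyl ring) and to C2, the (S) centre that carries H, the ring B aryloxy oxygen and the CH2OH carbon C3. The C2–H bond is acidified by the ketone, so base would epimerise C2 or expel the oxygen on C3.
2. Key disconnection: the C1(=O)–C1(ring A) bond, made last and without base from an (S)-S-phenyl thioester and a ring A boronic acid under palladium/copper catalysis (Liebeskind–Srogl acyl coupling).
3. Thioester: the C2–O(ring B) bond comes from Mitsunobu inversion of a 3-O-silyl (R)-glycerate (from the (R)-glycerate acetonide) with tert-butyl vanillate, followed by methyl ester to thioester exchange.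
4. Boronic acid: 4-bromo-2,6-dimethoxyphenol is protected as its methoxymethyl ether, then bromine–lithium exchange and borylation.
5. No ring is formed: rings A and B are bought as benzene derivatives. One acid treatment at the end frees the alcohol, the phenol and the carboxylic acid.

Key step: step 8

Remark: the ring A phenol is carried as a methoxymethyl ether and not as a benzyl ether, so that all three protecting groups fall in one acid step and no hydrogenation is run beside the aryl ketone; C2 is (S) with the order O-aryl > C1 carbonyl > C3 > H, and this order holds for the esters, the thioester and the ketones alike.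

**Route**

Step 1
Reactants: 1 methyl (R)-2,2-dimethyl-1,3-dioxolane-4-carboxylate
Product: 2 methyl (R)-2,3-dihydroxypropanoate
Conditions: Dowex 50WX8 (H+ form), MeOH–H2O 9:1, 25 °C; filter, concentrate
Reagents that add atoms: none
Why: Acid-catalysed acetonide hydrolysis frees the 1,2-diol without touching C2, so the (R) configuration is carried over, and methanol as cosolvent makes any ester exchange degenerate.

Step 2
Reactants: 2 methyl (R)-2,3-dihydroxypropanoate
Product: 3 methyl (R)-3-[(tert-butyldimethylsilyl)oxy]-2-hydroxypropanoate
Conditions: TBSCl (1.05 equiv), imidazole, CH2Cl2, 0 °C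
Reagents that add atoms: tert-butyldimethylsilyl chloride, CC(C)(C)[Si](C)(C)Cl
Why: Regioselective silyl ether formation, since the primary hydroxyl is far less hindered than the secondary hydroxyl beside the ester, so one equivalent of silyl chloride at 0 °C should silylate the oxygen on C3 only.

Step 3
Reactants: 4 vanillic acid (4-hydroxy-3-methoxybenzoic acid)
Product: 5 tert-butyl 4-hydroxy-3-methoxybenzoate
Conditions: Me2NCH(OtBu)2 (4 equiv), toluene, 80 °C
Reagents that add atoms: N,N-dimethylformamide di-tert-butyl acetal, CN(C)C(OC(C)(C)C)OC(C)(C)C
Why: Esterification with an amide acetal, in which the carboxylic acid protonates the reagent and the carboxylate is tert-butylated within the ion pair, while the much less acidic phenol should stay free.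

Step 4
Reactants: 3 methyl (R)-3-[(tert-butyldimethylsilyl)oxy]-2-hydroxypropanoate; 5 tert-butyl 4-hydroxy-3-methoxybenzoate
Product: 6 methyl (2S)-2-[4-(tert-butoxycarbonyl)-2-methoxyphenoxy]-3-[(tert-butyldimethylsilyl)oxy]propanoate
Conditions: PPh3, DIAD, THF, 0 → 25 °C
Reagents that add atoms: none
Why: Mitsunobu etherification, in which the phenol (acidified by its para ester) displaces the oxyphosphonium of the secondary carbinol in an SN2 reaction helped by the adjacent ester, so C2 is inverted from (R) to (S) and the stereocentre of the target is set here.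

Step 5
Reactants: 6 methyl (2S)-2-[4-(tert-butoxycarbonyl)-2-methoxyphenoxy]-3-[(tert-butyldimethylsilyl)oxy]propanoate
Product: 7 S-phenyl (2S)-2-[4-(tert-butoxycarbonyl)-2-methoxyphenoxy]-3-[(tert-butyldimethylsilyl)oxy]propanethioate
Conditions: AlMe3 (2.2 equiv), PhSH (2.2 equiv), CH2Cl2, 0 °C; then 6, 0 → 25 °C; aq. potassium sodium tartrate KNaC4H4O6
Reagents that add atoms: thiophenol, Sc1ccccc1
Why: Ester to thioester exchange with an aluminium thiolate (Me2AlSPh from AlMe3 and PhSH), a Lewis-acidic and non-basic reagent that should attack the unhindered aliphatic methyl ester and leave the hindered, conjugated tert-butyl benzoate, the silyl ether and the C2–H bond alone.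

Step 6
Reactants: 8 4-bromo-2,6-dimethoxyphenol
Product: 9 5-bromo-1,3-dimethoxy-2-(methoxymethoxy)benzene
Conditions: MOMCl, iPr2NEt, CH2Cl2, 0 → 25 °C
Reagents that add atoms: chloromethyl methyl ether, COCCl
Why: Phenol O-alkylation with a chloromethyl ether under amine base gives the methoxymethyl ether, which tolerates the organolithium and the neutral coupling and is removed in the final acid step.

Step 7
Reactants: 9 5-bromo-1,3-dimethoxy-2-(methoxymethoxy)benzene
Product: 12 [3,5-dimethoxy-4-(methoxymethoxy)phenyl]boronic acid, via aryllithium 10 (not isolated), via lithium aryltriisopropoxyborate 11 (not isolated)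
Conditions: n-BuLi, THF, −78 °C; B(OiPr)3, −78 → 0 °C; sat. aq. NH4Cl
Reagents that add atoms: triisopropyl borate, CC(C)OB(OC(C)C)OC(C)C; water, O
Why: Bromine–lithium exchange at −78 °C, borylation of the aryllithium and mild hydrolysis is the standard route to arylboronic acids, and the near-neutral work-up keeps the acetal.

Step 8
Reactants: 7 S-phenyl (2S)-2-[4-(tert-butoxycarbonyl)-2-methoxyphenoxy]-3-[(tert-butyldimethylsilyl)oxy]propanethioate; 12 [3,5-dimethoxy-4-(methoxymethoxy)phenyl]boronic acid
Product: 13 tert-butyl 4-{[(2S)-3-[(tert-butyldimethylsilyl)oxy]-1-[3,5-dimethoxy-4-(methoxymethoxy)phenyl]-1-oxopropan-2-yl]oxy}-3-methoxybenzoate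
Conditions: Pd2(dba)3 (2.5 mol%), tri(2-furyl)phosphine (15 mol%), copper thiophene-2-carboxylate CuO2CC4H3S (1.5 equiv), 12 (1.5 equiv), THF, 25 °C, Ar
Reagents that add atoms: none
Why: Zerovalent palladium (from Pd2(dba)3 and the furylphosphine) inserts into the acyl C–S bond of 7; the copper carboxylate (monovalent copper) binds the sulfur on palladium while its carboxylate oxygen coordinates boron, so the ring A aryl group passes to palladium without added base and reductive elimination forms the C1(=O)–C1(ring A) bond. The closest known reaction is the Liebeskind–Srogl coupling of thioesters of N-protected alpha-amino acids and alpha-alkoxy acids with arylboronic acids, which gives the ketones with the alpha centre intact. No ring closes and no stereocentre is created; the (S) centre at C2 is expected to be retained because neither 7 nor 13 meets a base and the reaction runs at room temperature. The step needs insertion into the thioester and not into the tert-butyl ester or the aryl ethers, which the far weaker and more polarisable C–S bond secures. It also needs ketone formation ahead of loss of CO from the acyl-palladium, which fast transmetalation of the electron-rich boronic acid with two free ortho positions should secure at 25 °C. Loss of the silyloxy group from C3 would require an enolate, which these conditions do not form.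

Step 9
Reactants: 13 tert-butyl 4-{[(2S)-3-[(tert-butyldimethylsilyl)oxy]-1-[3,5-dimethoxy-4-(methoxymethoxy)phenyl]-1-oxopropan-2-yl]oxy}-3-methoxybenzoate
Product: 14 4-{[(2S)-3-hydroxy-1-(4-hydroxy-3,5-dimethoxyphenyl)-1-oxopropan-2-yl]oxy}-3-methoxybenzoic acid (target)
Conditions: TFA–CH2Cl2–H2O 10:10:1, anisole, 0 → 25 °C; evaporate; MeOH–H2O, 25 °C
Reagents that add atoms: none
Why: Global acidolysis, in which the tert-butyl ester ionises to the tert-butyl cation (lost as isobutene or trapped by anisole) and the methoxymethyl acetal and the primary silyl ether are hydrolysed, while the base-sensitive centre at C2 is expected to hold under brief acid contact at or below 25 °C, and the stir in aqueous methanol cleaves any trifluoroacetate formed at the primary alcohol.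

**Compound list**

1 | methyl (R)-2,2-dimethyl-1,3-dioxolane-4-carboxylate | COC(=O)[C@H]1COC(C)(C)O1 | starting material
2 | methyl (R)-2,3-dihydroxypropanoate | COC(=O)[C@H](O)CO | intermediate
3 | methyl (R)-3-[(tert-butyldimethylsilyl)oxy]-2-hydroxypropanoate | COC(=O)[C@H](O)CO[Si](C)(C)C(C)(C)C | intermediate
4 | vanillic acid | COc1cc(C(=O)O)ccc1O | starting material
5 | tert-butyl 4-hydroxy-3-methoxybenzoate | COc1cc(C(=O)OC(C)(C)C)ccc1O | intermediate
6 | methyl (2S)-2-[4-(tert-butoxycarbonyl)-2-methoxyphenoxy]-3-[(tert-butyldimethylsilyl)oxy]propanoate | COc1cc(C(=O)OC(C)(C)C)ccc1O[C@@H](CO[Si](C)(C)C(C)(C)C)C(=O)OC | intermediate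
7 | S-phenyl (2S)-2-[4-(tert-butoxycarbonyl)-2-methoxyphenoxy]-3-[(tert-butyldimethylsilyl)oxy]propanethioate | COc1cc(C(=O)OC(C)(C)C)ccc1O[C@@H](CO[Si](C)(C)C(C)(C)C)C(=O)Sc1ccccc1 | intermediate
8 | 4-bromo-2,6-dimethoxyphenol | COc1cc(Br)cc(OC)c1O | starting material
9 | 5-bromo-1,3-dimethoxy-2-(methoxymethoxy)benzene | COCOc1c(OC)cc(Br)cc1OC | intermediate
10 | [3,5-dimethoxy-4-(methoxymethoxy)phenyl]lithium | [Li]c1cc(OC)c(OCOC)c(OC)c1 | intermediate
11 | lithium [3,5-dimethoxy-4-(methoxymethoxy)phenyl]tri(propan-2-yloxy)borate | [Li+].COCOc1c(OC)cc(cc1OC)[B-](OC(C)C)(OC(C)C)OC(C)C | intermediate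
12 | [3,5-dimethoxy-4-(methoxymethoxy)phenyl]boronic acid | COCOc1c(OC)cc(B(O)O)cc1OC | intermediate
13 | tert-butyl 4-{[(2S)-3-[(tert-butyldimethylsilyl)oxy]-1-[3,5-dimethoxy-4-(methoxymethoxy)phenyl]-1-oxopropan-2-yl]oxy}-3-methoxybenzoate | COc1cc(C(=O)OC(C)(C)C)ccc1O[C@@H](CO[Si](C)(C)C(C)(C)C)C(=O)c1cc(OC)c(OCOC)c(OC)c1 | intermediate
14 | 4-{[(2S)-3-hydroxy-1-(4-hydroxy-3,5-dimethoxyphenyl)-1-oxopropan-2-yl]oxy}-3-methoxybenzoic acid | COc1cc(C(=O)O)ccc1O[C@@H](CO)C(=O)c1cc(OC)c(O)c(OC)c1 | target

**Step count**

Total step count: 9. Longest linear sequence: 6 steps (steps 1, 2, 4, 5, 8, 9).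

**Steps most likely to fail**

Step 8. Transmetalation may be slow enough that the acyl-palladium loses CO, the electron-rich boronic acid may be protodeboronated, or copper thiolate and carboxylate may promote enolisation and erode the configuration at C2. The fallback is a Fukuyama-type acyl coupling with an organozinc in place of the boronic acid and the copper cofactor. It sets out from bromide 9 and thioester 7. Bromine–lithium exchange on 9 (n-BuLi, THF, −78 °C) would give aryllithium 10, and ZnCl2 in THF would convert it into [3,5-dimethoxy-4-(methoxymethoxy)phenyl]zinc chloride F1. F1 would then be coupled with 7 under PdCl2(PPh3)2 (a divalent palladium precatalyst that the organozinc reduces to zerovalent palladium) in THF–toluene at 25 °C. The route is rejoined at ketone 13.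

Step 5. Excess aluminium thiolate may cause beta-elimination of the silyloxy group, enolisation at C2, further addition at the new thioester, or attack at the tert-butyl ester. The fallback separates hydrolysis from thioester formation and sets out from ester 6. Me3SnOH in 1,2-dichloroethane at 70 °C, followed by a cold dilute HCl wash, would cleave only the methyl ester under neutral conditions and give (2S)-2-[4-(tert-butoxycarbonyl)-2-methoxyphenoxy]-3-[(tert-butyldimethylsilyl)oxy]propanoic acid F2. Redox condensation of F2 with PhSSPh and PBu3 in MeCN at 25 °C would then give the thioester without base. The route is rejoined at thioester 7.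

Step 4. Displacement at the flanked secondary carbinol may be slow, so that the reduced azodicarboxylate is alkylated instead, the silyl group migrates from the oxygen on C3 to the oxygen on C2 before activation, or inversion is incomplete. The fallback uses a sulfonate displacement and sets out from alcohol 3. Tf2O and 2,6-lutidine in CH2Cl2 at −78 °C would give methyl (2R)-3-[(tert-butyldimethylsilyl)oxy]-2-{[(trifluoromethyl)sulfonyl]oxy}propanoate F3. Phenol 5 with K2CO3 in MeCN at 0 °C would then displace the triflate by SN2 with clean inversion. The route is rejoined at ether 6.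

**Further compounds**

F1 | step 8 | [3,5-dimethoxy-4-(methoxymethoxy)phenyl]zinc chloride | COCOc1c(OC)cc([Zn]Cl)cc1OC
F2 | step 5 | (2S)-2-[4-(tert-butoxycarbonyl)-2-methoxyphenoxy]-3-[(tert-butyldimethylsilyl)oxy]propanoic acid | COc1cc(C(=O)OC(C)(C)C)ccc1O[C@@H](CO[Si](C)(C)C(C)(C)C)C(=O)O
F3 | step 4 | methyl (2R)-3-[(tert-butyldimethylsilyl)oxy]-2-{[(trifluoromethyl)sulfonyl]oxy}propanoate | COC(=O)[C@H](OS(=O)(=O)C(F)(F)F)CO[Si](C)(C)C(C)(C)C
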